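**Assumption:** the SMILES is read as the (2R,3R)-2,3-trans isomer; 1, 2, 3 and 7 are taken as catalogue chemicals.

## Retrosynthetic overview

1. The target is the O-methyl ether of a 7-hydroxy-2,3-dihydrobenzofuran.
2. Key disconnection: the oxygenated benzene ring and the dihydrofuran ring are formed together by gold-catalysed furan–yne benzannulation of an acyclic ynol ether. The furan oxygen becomes the C7 oxygen, and the furan C4 substituent becomes the C5 propenyl group.
3. The ynol ether comes from a (1R,2S) alcohol and trichloroethylene. Both stereocentres are set in one asymmetric hydrogenation with dynamic kinetic resolution of a racemic α-furyl ketone.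
4. The ketone comes from a one-pot α-arylation/Suzuki sequence on 2,4-dibromofuran.
5. Ring order: trimethoxyphenyl and furan rings are purchased; the benzene and dihydrofuran rings form simultaneously in step 4.

## Route

**Step 1**
Reactants: 1 1-(3,4,5-trimethoxyphenyl)propan-1-one; 2 2,4-dibromofuran; 3 (E)-prop-1-enylboronic acid pinacol ester
Product: 5 rac-2-{4-[(E)-prop-1-enyl]furan-2-yl}-1-(3,4,5-trimethoxyphenyl)propan-1-one, via bromo ketone 4 (not isolated)
Conditions: (DtBPF)PdCl2 (2 mol%), NaOtBu (2.2 equiv), THF, 60 °C; then 3 (1.3 equiv), aq K3PO4, 70 °C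
Reagents that add atoms: none
Why: Buchwald–Hartwig-type Pd-catalysed ketone α-arylation takes place at the more reactive α-C–Br (C2) of 2, and the remaining β-C–Br is then used in a stereoretentive Suzuki–Miyaura coupling with the E-alkenylboronate in the same pot; the α-stereocentre is deliberately formed racemic because step 2 resolves it dynamically.

**Step 2**
Reactants: 5 rac-2-{4-[(E)-prop-1-enyl]furan-2-yl}-1-(3,4,5-trimethoxyphenyl)propan-1-one
Product: 6 (1R,2S)-2-{4-[(E)-prop-1-enyl]furan-2-yl}-1-(3,4,5-trimethoxyphenyl)propan-1-ol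
Conditions: trans-RuCl2[(S)-xylbinap][(S)-daipen] (0.5 mol%), t-BuOK (20 mol%), H2 (10 atm), i-PrOH, 25 °C
Reagents that add atoms: none
Why: Noyori asymmetric hydrogenation with dynamic kinetic resolution: t-BuOK racemises the α-C–H (activated by both C=O and furyl), the (S,S)-catalyst sets the (R)-carbinol as for aryl alkyl ketones, and only the ketone enantiomer whose Felkin–Anh face matches the catalyst reduces quickly, which fixes C2 as S (the relative configuration that becomes 2,3-trans in the ring); the Ru–diphosphine/diamine catalyst does not reduce the C=C bond or the furan.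

**Step 3**
Reactants: 6 (1R,2S)-2-{4-[(E)-prop-1-enyl]furan-2-yl}-1-(3,4,5-trimethoxyphenyl)propan-1-ol; 7 trichloroethylene
Product: 10 5-[(1R,2S)-1-(ethynyloxy)-2-{4-[(E)-prop-1-enyl]furan-2-yl}propyl]-1,2,3-trimethoxybenzene, via dichlorovinyl ether 8 (not isolated), via lithium acetylide 9 (not isolated)
Conditions: KH, THF, 0 °C; 7, −50 °C → rt; then n-BuLi (2.5 equiv), −78 → −40 °C; cold aq NaHCO3; fast filtration through Et3N-deactivated silica, used at once
Reagents that add atoms: none
Why: Greene ynol ether synthesis: the potassium alkoxide adds to dichloroacetylene generated in situ from 7, then n-BuLi causes dehydrochlorination and Cl/Li exchange to the lithium alkoxyacetylide, which is protonated on quench; the C–O bond of the carbinol is retained, so neither stereocentre is touched.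

**Step 4**
Reactants: 10 5-[(1R,2S)-1-(ethynyloxy)-2-{4-[(E)-prop-1-enyl]furan-2-yl}propyl]-1,2,3-trimethoxybenzene
Product: 12 (2R,3R)-3-methyl-5-[(E)-prop-1-enyl]-2-(3,4,5-trimethoxyphenyl)-2,3-dihydro-1-benzofuran-7-ol, via arene oxide 11 (not isolated)
Conditions: (Mes3P)AuNTf2 (2 mol%), 4 Å MS, CH2Cl2, −20 °C → rt
Reagents that add atoms: none
Why: Gold-catalysed furan–yne phenol synthesis (Hashmi benzannulation): the furan C2=C3 bond attacks the Au-activated ynol ether at its O-bearing carbon (5-exo), the cyclopropyl gold carbenoid opens the furan to a carbonyl-conjugated carbenoid that closes to the oxepine/arene oxide, and the oxide opens towards the cation stabilised by the ring oxygen so that the former furan oxygen ends as the C7 phenol; benzene and dihydrofuran rings form in one operation, and the pre-set stereocentres are not involved, so they become C2 (R) and C3 (R), trans.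

**Step 5**
Reactants: 12 (2R,3R)-3-methyl-5-[(E)-prop-1-enyl]-2-(3,4,5-trimethoxyphenyl)-2,3-dihydro-1-benzofuran-7-ol
Product: 13 (2R,3R)-7-methoxy-3-methyl-5-[(E)-prop-1-enyl]-2-(3,4,5-trimethoxyphenyl)-2,3-dihydro-1-benzofuran
Conditions: MeI, K2CO3, acetone, 45 °C
Reagents that add atoms: iodomethane (MeI), CI
Why: Williamson ether synthesis on the only acidic site (the phenol); the mild carbonate base does not affect the benzylic stereocentres or the E-alkene.

## Compound list

1 | 1-(3,4,5-trimethoxyphenyl)propan-1-one | CCC(=O)c1cc(OC)c(OC)c(OC)c1 | starting material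
2 | 2,4-dibromofuran | Brc1cc(Br)co1 | starting material
3 | (E)-prop-1-enylboronic acid pinacol ester | C/C=C/B1OC(C)(C)C(C)(C)O1 | starting material
4 | rac-2-(4-bromofuran-2-yl)-1-(3,4,5-trimethoxyphenyl)propan-1-one (bromo ketone, formed in the flask in step 1) | CC(c1cc(Br)co1)C(=O)c1cc(OC)c(OC)c(OC)c1 | intermediate
5 | rac-2-{4-[(E)-prop-1-enyl]furan-2-yl}-1-(3,4,5-trimethoxyphenyl)propan-1-one | C/C=C/c1coc(c1)C(C)C(=O)c1cc(OC)c(OC)c(OC)c1 | intermediate
6 | (1R,2S)-2-{4-[(E)-prop-1-enyl]furan-2-yl}-1-(3,4,5-trimethoxyphenyl)propan-1-ol | C/C=C/c1coc(c1)[C@@H](C)[C@@H](O)c1cc(OC)c(OC)c(OC)c1 | intermediate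
7 | trichloroethylene | ClC=C(Cl)Cl | starting material
8 | 5-[(1R,2S)-1-{[(E)-1,2-dichloroethenyl]oxy}-2-{4-[(E)-prop-1-enyl]furan-2-yl}propyl]-1,2,3-trimethoxybenzene (dichlorovinyl ether, formed in the flask in step 3) | C/C=C/c1coc(c1)[C@@H](C)[C@@H](O/C(Cl)=C\Cl)c1cc(OC)c(OC)c(OC)c1 | intermediate
9 | lithium acetylide of 10 (formed in the flask in step 3) | C/C=C/c1coc(c1)[C@@H](C)[C@@H](OC#C[Li])c1cc(OC)c(OC)c(OC)c1 | intermediate
10 | 5-[(1R,2S)-1-(ethynyloxy)-2-{4-[(E)-prop-1-enyl]furan-2-yl}propyl]-1,2,3-trimethoxybenzene | C/C=C/c1coc(c1)[C@@H](C)[C@@H](OC#C)c1cc(OC)c(OC)c(OC)c1 | intermediate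
11 | (2R,3R)-6,7-epoxy-3-methyl-5-[(E)-prop-1-enyl]-2-(3,4,5-trimethoxyphenyl)-2,3,6,7-tetrahydro-1-benzofuran (arene oxide, epoxide face not defined, formed in the flask in step 4) | C/C=C/C1=CC2=C(C3OC13)O[C@@H](c1cc(OC)c(OC)c(OC)c1)[C@@H]2C | intermediate
12 | (2R,3R)-3-methyl-5-[(E)-prop-1-enyl]-2-(3,4,5-trimethoxyphenyl)-2,3-dihydro-1-benzofuran-7-ol | C/C=C/c1cc(O)c2c(c1)[C@@H](C)[C@H](c1cc(OC)c(OC)c(OC)c1)O2 | intermediate
13 | (2R,3R)-7-methoxy-3-methyl-5-[(E)-prop-1-enyl]-2-(3,4,5-trimethoxyphenyl)-2,3-dihydro-1-benzofuran | C/C=C/c1cc(OC)c2c(c1)[C@@H](C)[C@H](c1cc(OC)c(OC)c(OC)c1)O2 | target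

## Step count

Total steps: 5. Longest linear sequence: 5 (from 1 or 2 to 13).

## Steps most likely to fail, with fallbacks

**Step 4 (gold benzannulation; the 4-alkenyl, 5-unsubstituted furan and the labile benzylic ynol ether are untested in this reaction).** The fallback sets out from 1 and comes back at 13. It gives up the benzannulation and closes only the dihydrofuran ring on a ready-made arene. Commercial 5-bromovanillin is protected (MOMCl, i-Pr2NEt, CH2Cl2) as 3-bromo-5-methoxy-4-(methoxymethoxy)benzaldehyde F5. E-selective Julia–Kocienski olefination with 5-(ethylsulfonyl)-1-phenyl-1H-tetrazole (KHMDS, DME, −60 °C) gives 1-bromo-3-methoxy-2-(methoxymethoxy)-5-[(E)-prop-1-enyl]benzene F6. Pd-catalysed α-arylation of 1 with F6 under the step 1 conditions gives the racemic ketone 2-{3-methoxy-2-(methoxymethoxy)-5-[(E)-prop-1-enyl]phenyl}-1-(3,4,5-trimethoxyphenyl)propan-1-one F7. The step 2 hydrogenation then gives the (1R,2R) alcohol 2-{3-methoxy-2-(methoxymethoxy)-5-[(E)-prop-1-enyl]phenyl}-1-(3,4,5-trimethoxyphenyl)propan-1-ol F8. Mild acid (cat. HCl, MeOH, 0 °C → rt) removes the MOM group, and the free phenol traps the trimethoxybenzylic cation. C3 is fixed by the hydrogenation and the ring closes 2,3-trans, giving 13 directly.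

**Step 3 (ynol ether from a hindered, electron-rich benzylic alkoxide via dichloroacetylene).** The fallback sets out from 6 and comes back at 10 through 9. It builds the alkyne one carbon at a time. Alcohol 6 is formylated (formic acetic anhydride, pyridine, 0 °C) to (1R,2S)-2-{4-[(E)-prop-1-enyl]furan-2-yl}-1-(3,4,5-trimethoxyphenyl)propyl formate F3. Dibromo-olefination of the formate carbonyl (CBr4, PPh3, CH2Cl2) gives the 2,2-dibromovinyl ether 5-[(1R,2S)-1-[(2,2-dibromoethenyl)oxy]-2-{4-[(E)-prop-1-enyl]furan-2-yl}propyl]-1,2,3-trimethoxybenzene F4. n-BuLi (2.2 equiv, THF, −78 °C) then causes Br/Li exchange and a Fritsch–Buttenberg–Wiechell-type 1,2-shift to the lithium acetylide 9, which is quenched to 10 as in the main route.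

**Step 1 (α-arylation with a 2-bromofuran and a one-pot second coupling).** The fallback sets out from 1 and 2 and comes back at 4, which is now isolated. It reverses the polarity of the C–C bond formation. Ketone 1 is α-brominated (CuBr2, EtOAc/CHCl3, reflux) to 2-bromo-1-(3,4,5-trimethoxyphenyl)propan-1-one F1. Dibromide 2 undergoes C2-selective Br/Li exchange (n-BuLi, Et2O, −78 °C) and transmetalation with ZnCl2 to (4-bromofuran-2-yl)zinc chloride F2. Ni-catalysed Negishi coupling of the α-bromo ketone with the heteroarylzinc (NiCl2·glyme, bipyridine-type ligand, THF/DMA, −30 °C) gives bromo ketone 4. The Suzuki coupling with 3 is then run as a separate operation to reach 5.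

## Further compounds

F1 | step 1 | 2-bromo-1-(3,4,5-trimethoxyphenyl)propan-1-one (racemic) | CC(Br)C(=O)c1cc(OC)c(OC)c(OC)c1
F2 | step 1 | (4-bromofuran-2-yl)zinc chloride | Cl[Zn]c1cc(Br)co1
F3 | step 3 | (1R,2S)-2-{4-[(E)-prop-1-enyl]furan-2-yl}-1-(3,4,5-trimethoxyphenyl)propyl formate | C/C=C/c1coc(c1)[C@@H](C)[C@@H](OC=O)c1cc(OC)c(OC)c(OC)c1
F4 | step 3 | 5-[(1R,2S)-1-[(2,2-dibromoethenyl)oxy]-2-{4-[(E)-prop-1-enyl]furan-2-yl}propyl]-1,2,3-trimethoxybenzene | C/C=C/c1coc(c1)[C@@H](C)[C@@H](OC=C(Br)Br)c1cc(OC)c(OC)c(OC)c1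
F5 | step 4 | 3-bromo-5-methoxy-4-(methoxymethoxy)benzaldehyde | O=Cc1cc(Br)c(OCOC)c(OC)c1
F6 | step 4 | 1-bromo-3-methoxy-2-(methoxymethoxy)-5-[(E)-prop-1-enyl]benzene | C/C=C/c1cc(Br)c(OCOC)c(OC)c1
F7 | step 4 | rac-2-{3-methoxy-2-(methoxymethoxy)-5-[(E)-prop-1-enyl]phenyl}-1-(3,4,5-trimethoxyphenyl)propan-1-one | C/C=C/c1cc(OC)c(OCOC)c(c1)C(C)C(=O)c1cc(OC)c(OC)c(OC)c1
F8 | step 4 | (1R,2R)-2-{3-methoxy-2-(methoxymethoxy)-5-[(E)-prop-1-enyl]phenyl}-1-(3,4,5-trimethoxyphenyl)propan-1-ol | C/C=C/c1cc(OC)c(OCOC)c(c1)[C@@H](C)[C@@H](O)c1cc(OC)c(OC)c(OC)c1
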